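**Retrosynthetic overview** (locants are the azulene numbering of target 20: C3 hydroxy-isopropyl, C3a-H/C8a-Me ring fusion, C5 CO2H, C6 C=O, C7 2-oxopropyl, C8 enol ester)
1. 20 ⇐ 17 by unmasking (two tert-butyl esters, loss of CO2 at C7, silyl ether). The key bond is the enol-ester C–O bond of 17, made late by E-selective O-acylation of aldehyde 15.
2. 15 ⇐ 13 (alkylation at C7) ⇐ 11 by an amine-catalysed 7-exo Michael cyclisation (C7–C8 bond; seven-membered ring formed second).
3. 11 ⇐ lactol 7 + di-tert-butyl 3-oxopentanedioate (Knoevenagel C4–C5 bond, with a temporary C–O tether to the tertiary alcohol), then cross-metathesis with crotonaldehyde.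
4. 7 ⇐ enal 4 by conjugate vinylation (quaternary C8a) and lactol formation (a C–O bond that locks C3a).
5. 4 ⇐ (S)-α-terpineol by ozonolysis/aldol (cyclopentane ring formed first; C3 from the chiral pool).

Assumption: (S)-(−)-α-terpineol is bought in high enantiomeric purity (otherwise one hydration step from (S)-limonene), and compounds that can exist as lactol, oxa-Michael or enol tautomers are drawn in the form named.

**Step 1**
Reactants: 1 (S)-(−)-α-terpineol
Product: 2 trimethylsilyl ether of 1
Conditions: Me3SiCl, imidazole, DMF, 23 °C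
Reagents that add atoms: chlorotrimethylsilane C[Si](C)(C)Cl
Why: Silylation (silyl ether protection) of the tertiary alcohol keeps the hydroxyl out of the aldol and cuprate steps, and the C3 stereocentre is carried over unchanged from the chiral pool.

**Step 2**
Reactants: 2 trimethylsilyl ether of 1
Product: 4 (5S)-2-methyl-5-[2-(trimethylsilyloxy)propan-2-yl]cyclopent-1-ene-1-carbaldehyde, via keto aldehyde 3 (not isolated)
Conditions: O3, CH2Cl2, −78 °C; PPh3; then piperidine (cat.), AcOH (cat.), PhMe, 80 °C
Reagents that add atoms: ozone [O-][O+]=O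
Why: Ozonolysis cleaves the only alkene and the enamine-mediated intramolecular aldol condensation closes the cyclopentene through the aldehyde α-carbon, as is well known for the limonene series, without touching the stereocentre.

**Step 3**
Reactants: 4 (5S)-2-methyl-5-[2-(trimethylsilyloxy)propan-2-yl]cyclopent-1-ene-1-carbaldehyde
Product: 7 cis-fused lactol 3,3,6-trimethyl-6-vinylhexahydro-1H-cyclopenta[c]furan-1-ol, via bis-silyl enol ether 5 (not isolated), via hydroxy aldehyde 6 (not isolated)
Conditions: CH2=CHMgBr, CuBr·SMe2 (10 mol%), Me3SiCl, HMPA, THF, −78 °C; then K2CO3, MeOH, 23 °C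
Reagents that add atoms: vinylmagnesium bromide C=C[Mg]Br
Why: Copper-catalysed conjugate addition of the Grignard reagent occurs anti to the bulky pseudo-axial silyloxy-isopropyl group and so sets the quaternary C8a centre with methyl cis to that group, and after methanolysis of both silyl groups base-mediated epimerisation at C3a is funnelled into the only epimer that can close to the cis-fused lactol (hemiacetal C–O bond formation under thermodynamic control), which fixes C3a.

**Step 4**
Reactants: 7 cis-fused lactol; 8 di-tert-butyl 3-oxopentanedioate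
Product: 9 di-tert-butyl 2-(3,3,6-trimethyl-6-vinylhexahydro-1H-cyclopenta[c]furan-1-yl)-3-oxopentanedioate
Conditions: 8 (3 equiv), piperidine (20 mol%), AcOH (20 mol%), 4 Å sieves, PhMe, 50 °C
Reagents that add atoms: none
Why: Knoevenagel condensation of the lactol (through its open hydroxy aldehyde) with the symmetrical β-keto diester is followed by oxa-Michael addition of the tertiary hydroxyl, giving the tetrahydrofuran adduct that keeps C3a locked and masks the later ring enone; the new exo centre at the furan C1 and the enolisable centre beside it are removed again later.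

**Step 5**
Reactants: 9 tetrahydrofuran adduct; 10 (E)-but-2-enal
Product: 11 di-tert-butyl 2-{3,3,6-trimethyl-6-[(E)-3-oxoprop-1-enyl]hexahydro-1H-cyclopenta[c]furan-1-yl}-3-oxopentanedioate
Conditions: 10 (5 equiv), second-generation Hoveyda–Grubbs catalyst RuCl2(H2IMes)(=CH–C6H4-2-OiPr) (5 mol%), PhMe, 60 °C
Reagents that add atoms: none
Why: Olefin cross-metathesis of the hindered vinyl group with excess crotonaldehyde gives the E-enal under thermodynamic control with loss of propene.

**Step 6**
Reactants: 11 enal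
Product: 13 bicyclic keto diester aldehyde (tertiary trimethylsilyl ether), via oxa-bridged tricyclic aldehyde 12 (not isolated)
Conditions: (R)-2-[diphenyl(trimethylsilyloxy)methyl]pyrrolidine (20 mol%), PhCO2H (20 mol%), PhMe (0.02 M), 23 °C; then N-(trimethylsilyl)imidazole, 40 °C
Reagents that add atoms: N-(trimethylsilyl)imidazole C[Si](C)(C)n1ccnc1
Why: Proposed new method: iminium-ion activation of the E-enal by the chiral secondary amine lets the β-keto ester enol add 7-exo-trig to the Re face of the β-carbon (the face left open by the diphenyl(silyloxy)methyl group, and in a chair-like transition state the one that puts the side chain equatorial), which sets C8 and closes the seven-membered ring, after which amine-mediated retro-oxa-Michael opening of the tetrahydrofuran is made irreversible by O-silylation; the closest known reactions are amine-catalysed intermolecular and 5-/6-exo intramolecular Michael additions of 1,3-dicarbonyl compounds to enals, not yet shown for a seven-membered carbocycle on a neopentyl-type enal.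

**Step 7**
Reactants: 13 bicyclic keto diester aldehyde; 14 1-chloropropan-2-one
Product: 15 7-(2-oxopropyl) keto diester aldehyde (quaternary C7)
Conditions: K2CO3, NaI (cat.), MeCN, 23 °C
Reagents that add atoms: none
Why: SN2 C-alkylation of the β-keto ester enolate (the only strongly acidic C–H left) installs the 2-oxopropyl group anti to the C8 side chain, and the configuration at C7 is not critical because it is reset after decarboxylation.

**Step 8**
Reactants: 15 7-(2-oxopropyl) keto diester aldehyde; 16 3-methylbut-2-enoic acid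
Product: 17 E-enol ester 8-{(E)-2-[(3-methylbut-2-enoyl)oxy]ethenyl} analogue of 15
Conditions: 16 (3 equiv), DCC (1.5 equiv), PhMe, 23 °C; then 15, DMAP (1.5 equiv), 50 °C
Reagents that add atoms: none
Why: DMAP-mediated O-acylation of the aldehyde enol by the anhydride made in the flask (Steglich-type acyl transfer) forms the enol-ester C–O bond, and because this acyl transfer is reversible the geometry is under thermodynamic control and E is favoured (expected ≥10:1, the Z isomer having allylic strain with the doubly neopentyl C8 carbon), while the C6 ketone has no α-hydrogen, the methyl ketone is far less acidic and the tertiary hydroxyl is silylated.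

**Step 9**
Reactants: 17 E-enol ester
Product: 20 CNP0290717.1 (target), via tris-silyl compound 18 (not isolated), via diacid 19 (not isolated)
Conditions: Me3SiOTf, 2,6-lutidine, CH2Cl2, 0 °C; then MeOH, aq. citric acid, 23 → 40 °C
Reagents that add atoms: none
Why: Silyl-triflate-mediated tert-butyl ester cleavage (loss of isobutene) and mild acidic methanolysis give the diacid, whose β-keto acid at quaternary C7 decarboxylates while the C5 acid on the ring alkene cannot (it would need a ring allene), and ketonisation or equilibration through the enol places the 2-oxopropyl group trans-diequatorial to the C8 substituent, the configuration the natural product holds at this epimerisable centre.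

**Compound list**
1 | (S)-(−)-α-terpineol, 2-[(1S)-4-methylcyclohex-3-en-1-yl]propan-2-ol | CC1=CC[C@@H](C(C)(C)O)CC1 | starting material
2 | trimethyl({2-[(1S)-4-methylcyclohex-3-en-1-yl]propan-2-yl}oxy)silane | CC1=CC[C@@H](C(C)(C)O[Si](C)(C)C)CC1 | intermediate
3 | (3S)-6-oxo-3-[2-(trimethylsilyloxy)propan-2-yl]heptanal | O=CC[C@@H](C(C)(C)O[Si](C)(C)C)CCC(C)=O | intermediate
4 | (5S)-2-methyl-5-[2-(trimethylsilyloxy)propan-2-yl]cyclopent-1-ene-1-carbaldehyde | CC1=C(C=O)[C@@H](C(C)(C)O[Si](C)(C)C)CC1 | intermediate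
5 | bis-silyl enol ether of the 1,4-adduct (vinyl trans to the silyloxy-isopropyl group) | C[C@]1(C=C)CC[C@H](C(C)(C)O[Si](C)(C)C)C1=CO[Si](C)(C)C | intermediate
6 | 5-(2-hydroxypropan-2-yl)-2-methyl-2-vinylcyclopentane-1-carbaldehyde (methyl cis to the hydroxy-isopropyl group, mixture at C1) | C[C@]1(C=C)CC[C@H](C(C)(C)O)C1C=O | intermediate
7 | cis-fused lactol, 3,3,6-trimethyl-6-vinylhexahydro-1H-cyclopenta[c]furan-1-ol (6-methyl on the furan face, anomer mixture) | OC1OC(C)(C)[C@H]2CC[C@](C)(C=C)[C@@H]12 | intermediate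
8 | di-tert-butyl 3-oxopentanedioate | CC(C)(C)OC(=O)CC(=O)CC(=O)OC(C)(C)C | starting material
9 | di-tert-butyl 2-(3,3,6-trimethyl-6-vinylhexahydro-1H-cyclopenta[c]furan-1-yl)-3-oxopentanedioate (exo at furan C1, diester C2 enolisable) | CC(C)(C)OC(=O)CC(=O)C(C(=O)OC(C)(C)C)[C@@H]1OC(C)(C)[C@H]2CC[C@](C)(C=C)[C@@H]12 | intermediate
10 | (E)-but-2-enal (crotonaldehyde) | C/C=C/C=O | starting material
11 | di-tert-butyl 2-{3,3,6-trimethyl-6-[(E)-3-oxoprop-1-enyl]hexahydro-1H-cyclopenta[c]furan-1-yl}-3-oxopentanedioate | CC(C)(C)OC(=O)CC(=O)C(C(=O)OC(C)(C)C)[C@@H]1OC(C)(C)[C@H]2CC[C@](C)(/C=C/C=O)[C@@H]12 | intermediate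
12 | oxa-bridged tricyclic keto diester aldehyde (Michael adduct, tetrahydrofuran still closed) | CC(C)(C)OC(=O)C3C(=O)C(C(=O)OC(C)(C)C)[C@@H]1OC(C)(C)[C@H]2CC[C@](C)([C@H]3CC=O)[C@@H]12 | intermediate
13 | di-tert-butyl 8a-methyl-6-oxo-8-(2-oxoethyl)-3-[2-(trimethylsilyloxy)propan-2-yl]-1,2,3,3a,6,7,8,8a-octahydroazulene-5,7-dicarboxylate (C3, C3a, C8, C8a as in 20; C7 epimerisable) | CC(C)(C)OC(=O)C1C(=O)C(C(=O)OC(C)(C)C)=C[C@H]2[C@@H](C(C)(C)O[Si](C)(C)C)CC[C@]2(C)[C@H]1CC=O | intermediate
14 | 1-chloropropan-2-one (chloroacetone) | CC(=O)CCl | starting material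
15 | 7-(2-oxopropyl) derivative of 13 (quaternary C7, 2-oxopropyl trans to the C8 side chain) | CC(=O)C[C@]1(C(=O)OC(C)(C)C)C(=O)C(C(=O)OC(C)(C)C)=C[C@H]2[C@@H](C(C)(C)O[Si](C)(C)C)CC[C@]2(C)[C@H]1CC=O | intermediate
16 | 3-methylbut-2-enoic acid (senecioic acid) | CC(C)=CC(=O)O | starting material
17 | E-enol ester, 8-{(E)-2-[(3-methylbut-2-enoyl)oxy]ethenyl} analogue of 15 | CC(=O)C[C@]1(C(=O)OC(C)(C)C)C(=O)C(C(=O)OC(C)(C)C)=C[C@H]2[C@@H](C(C)(C)O[Si](C)(C)C)CC[C@]2(C)[C@H]1/C=C/OC(=O)C=C(C)C | intermediate
18 | bis(trimethylsilyl) ester and tertiary trimethylsilyl ether of 19 | CC(=O)C[C@]1(C(=O)O[Si](C)(C)C)C(=O)C(C(=O)O[Si](C)(C)C)=C[C@H]2[C@@H](C(C)(C)O[Si](C)(C)C)CC[C@]2(C)[C@H]1/C=C/OC(=O)C=C(C)C | intermediate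
19 | diacid, 7-carboxy derivative of 20 | CC(=O)C[C@]1(C(=O)O)C(=O)C(C(=O)O)=C[C@H]2[C@@H](C(C)(C)O)CC[C@]2(C)[C@H]1/C=C/OC(=O)C=C(C)C | intermediate
20 | CNP0290717.1, (3S,3aS,7S,8S,8aS)-3-(2-hydroxypropan-2-yl)-8a-methyl-8-{(E)-2-[(3-methylbut-2-enoyl)oxy]ethenyl}-6-oxo-7-(2-oxopropyl)-1,2,3,3a,6,7,8,8a-octahydroazulene-5-carboxylic acid | CC(=O)C[C@@H]1C(=O)C(C(=O)O)=C[C@H]2[C@@H](C(C)(C)O)CC[C@]2(C)[C@H]1/C=C/OC(=O)C=C(C)C | target

**Step count**
Total steps: 9. Longest linear sequence: 9 steps (1 → 20).

**Three steps most likely to fail**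

Step 4 (Knoevenagel on a very hindered lactol). Fallback: replace amine catalysis by oxocarbenium chemistry. It sets out from 7: acetylation (Ac2O, pyridine) gives the lactol acetate F1; separately 8 is converted (Me3SiCl, Et3N) into di-tert-butyl 3-(trimethylsilyloxy)pent-2-enedioate F2; Me3SiOTf (cat.) in CH2Cl2 at −78 °C joins them by Lewis-acid C-glycosylation (Mukaiyama-type addition to the oxocarbenium ion), and the route is rejoined at 9.

Step 6 (the proposed new step: seven-membered ring closure, catalyst/substrate matching, competing attack by the second dicarbonyl carbon). Fallback with known chemistry: from 11, Me3SiOTf/Et3N gives the ring-opened silyl dienol ether F3 (tertiary alcohol silylated, alkylidene β-keto ester, silyl enol ether on the nucleophilic carbon). BF3·OEt2 at −78 °C then effects an intramolecular Mukaiyama–Michael addition under substrate control through the same chair-like transition state. Aqueous NaHCO3 work-up rejoins the route at 13.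

Step 8 (E/Z ratio, slow acyl transfer to a hindered enol, possible epimerisation at C3a under base). Fallback: build the enol ester by stereoretentive C–O cross-coupling instead of enol acylation. From 15, pyrrolidine gives the enamine F4, which CuCl/O2 cleaves to the one-carbon-shorter aldehyde F5. Takai-type olefination (Cl2CHB(pin), CrCl2, LiI) gives the E-alkenyl pinacol boronate F6, and NaIO4/NH4OAc frees the E-alkenylboronic acid F7. Copper-mediated Chan–Lam-type coupling with 16 (Cu(OAc)2, Et3N, 4 Å sieves, air) rejoins the route at 17.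

**Further compounds**
F1 | step 4 | lactol acetate of 7 | CC(=O)OC1OC(C)(C)[C@H]2CC[C@](C)(C=C)[C@@H]12
F2 | step 4 | di-tert-butyl 3-(trimethylsilyloxy)pent-2-enedioate | CC(C)(C)OC(=O)CC(O[Si](C)(C)C)=CC(=O)OC(C)(C)C
F3 | step 6 | ring-opened silyl dienol ether of 11 | CC(C)(C)OC(=O)C=C(O[Si](C)(C)C)C(C(=O)OC(C)(C)C)=C[C@H]1[C@@H](C(C)(C)O[Si](C)(C)C)CC[C@]1(C)/C=C/C=O
F4 | step 8 | pyrrolidine E-enamine of 15 | CC(=O)C[C@]1(C(=O)OC(C)(C)C)C(=O)C(C(=O)OC(C)(C)C)=C[C@H]2[C@@H](C(C)(C)O[Si](C)(C)C)CC[C@]2(C)[C@H]1/C=C/N3CCCC3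
F5 | step 8 | 8-formyl (one-carbon-shorter) aldehyde | CC(=O)C[C@]1(C(=O)OC(C)(C)C)C(=O)C(C(=O)OC(C)(C)C)=C[C@H]2[C@@H](C(C)(C)O[Si](C)(C)C)CC[C@]2(C)[C@H]1C=O
F6 | step 8 | E-alkenyl pinacol boronate | CC(=O)C[C@]1(C(=O)OC(C)(C)C)C(=O)C(C(=O)OC(C)(C)C)=C[C@H]2[C@@H](C(C)(C)O[Si](C)(C)C)CC[C@]2(C)[C@H]1/C=C/B3OC(C)(C)C(C)(C)O3
F7 | step 8 | E-alkenylboronic acid | CC(=O)C[C@]1(C(=O)OC(C)(C)C)C(=O)C(C(=O)OC(C)(C)C)=C[C@H]2[C@@H](C(C)(C)O[Si](C)(C)C)CC[C@]2(C)[C@H]1/C=C/B(O)O
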